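**Retrosynthetic overview**

- The target is reached from a 5-bromoflavone by exchange of C5–Br for C5–OH and then hydrogenolysis of three benzyl ethers (7-O, 2'-O, 5'-O).
- Ring C is the only ring built; rings A and B are bought as benzenes. It is opened at C3–C4 and at O1–C8a, a (3+3) annulation: a 2,6-dibromobenzoyl chloride supplies C4, C4a and C8a, and a ring B methoxymethyl ketone supplies C3, C2 and O1.
- The feature the plan rests on is that ring A is fully substituted and mirror-symmetric about the C4a···C7 axis. C5 and C8a, the two carbons flanking C4a, both carry oxygen; C6 and C8 both carry OMe; C7 carries OH. Ring A therefore maps onto syringic acid (carboxyl carbon = C4, C1 = C4a), and a symmetric 2,6-dibromide suffices: either bromide can become C8a–O1 and the other is left at C5.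
- The acid chloride comes from syringic acid (O-benzylation, saponification, 2,6-dibromination, chlorination). The ketone comes from 2-methoxyhydroquinone (benzylation, para-bromination, Br/Li exchange and acylation by the Weinreb amide of methoxyacetyl chloride).

Key step: step 9

Remark on the chemistry: the target is achiral. The only stereogenic elements on the way (the central carbon of the intermediate 1,3-diketone in its keto form, and the enolate geometry) are transient and are drawn without configuration where they are not controlled.

**Route**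

Step 1
Reactants: 1 syringic acid (4-hydroxy-3,5-dimethoxybenzoic acid)
Product: 2 benzyl 4-(benzyloxy)-3,5-dimethoxybenzoate
Conditions: BnBr (2.4 equiv), K2CO3 (3 equiv), DMF, 60 °C
Reagents that add atoms: benzyl bromide, BrCc1ccccc1
Why: Double Williamson O-alkylation (SN2) of the phenoxide and the carboxylate is routine and masks the future C7 oxygen as a benzyl ether that should last until the final hydrogenolysis.

Step 2
Reactants: 2 benzyl 4-(benzyloxy)-3,5-dimethoxybenzoate
Product: 3 4-(benzyloxy)-3,5-dimethoxybenzoic acid
Conditions: NaOH (3 equiv), THF/MeOH/H2O, 60 °C; then aq HCl to pH 2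
Reagents that add atoms: sodium hydroxide, [Na+].[OH-]
Why: Saponification of the unhindered benzyl ester (acyl–oxygen cleavage by hydroxide) should free the acid while the aryl benzyl ether is inert to base.

Step 3
Reactants: 3 4-(benzyloxy)-3,5-dimethoxybenzoic acid
Product: 4 4-(benzyloxy)-2,6-dibromo-3,5-dimethoxybenzoic acid
Conditions: Br2 (2.2 equiv), NaOAc (3 equiv), AcOH, 20 → 40 °C, dark
Reagents that add atoms: bromine, BrBr
Why: Electrophilic aromatic bromination should take both free ring positions, each of which is ortho to one methoxy group and para to the other, while the acetate buffer removes HBr so that the benzyl ether is not cleaved.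

Step 4
Reactants: 4 4-(benzyloxy)-2,6-dibromo-3,5-dimethoxybenzoic acid
Product: 5 4-(benzyloxy)-2,6-dibromo-3,5-dimethoxybenzoyl chloride
Conditions: (COCl)2 (1.5 equiv), DMF (cat.), CH2Cl2, 0 °C → rt
Reagents that add atoms: oxalyl chloride, O=C(Cl)C(=O)Cl
Why: Vilsmeier-type activation with oxalyl chloride and catalytic DMF converts even di-ortho-substituted benzoic acids into acid chlorides under cold conditions that leave the benzyl and methyl ethers alone.

Step 5
Reactants: 6 methoxyacetyl chloride
Product: 7 N,2-dimethoxy-N-methylacetamide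
Conditions: MeNHOMe·HCl (1.1 equiv), Et3N (2.3 equiv), CH2Cl2, 0 °C → rt
Reagents that add atoms: N,O-dimethylhydroxylamine hydrochloride, CNOC.Cl
Why: N-Acylation of N,O-dimethylhydroxylamine by the acid chloride (Weinreb amide formation) is reliable and provides an acyl donor that accepts an aryllithium only once.

Step 6
Reactants: 8 2-methoxyhydroquinone (2-methoxybenzene-1,4-diol)
Product: 9 1,4-bis(benzyloxy)-2-methoxybenzene
Conditions: BnBr (2.3 equiv), K2CO3 (3 equiv), DMF, N2, 60 °C
Reagents that add atoms: benzyl bromide, BrCc1ccccc1
Why: Williamson etherification of both phenols, run under nitrogen because the hydroquinone anion is air-sensitive, protects the future 2'- and 5'-hydroxyl groups.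

Step 7
Reactants: 9 1,4-bis(benzyloxy)-2-methoxybenzene
Product: 10 1,4-bis(benzyloxy)-2-bromo-5-methoxybenzene
Conditions: NBS (1.05 equiv), MeCN, 0 °C → rt, dark
Reagents that add atoms: N-bromosuccinimide, O=C1CCC(=O)N1Br
Why: Electrophilic aromatic bromination should go to the position para to the methoxy group and ortho to a benzyloxy group, the only unhindered site activated by two alkoxy groups (the site between two oxygens is crowded and the third has a single ortho donor).

Step 8
Reactants: 10 1,4-bis(benzyloxy)-2-bromo-5-methoxybenzene; 7 N,2-dimethoxy-N-methylacetamide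
Product: 12 1-[2,5-bis(benzyloxy)-4-methoxyphenyl]-2-methoxyethanone, via aryllithium 11 (not isolated)
Conditions: n-BuLi (1.05 equiv), THF, −78 °C; then 7 (1.2 equiv), −78 → 0 °C; aq NH4Cl
Reagents that add atoms: none
Why: Bromine–lithium exchange at −78 °C outruns benzylic deprotonation and the aryllithium adds once to the Weinreb amide because the chelated tetrahedral adduct collapses only on work-up (Weinreb ketone synthesis), which avoids a Lewis-acid Friedel–Crafts acylation that would endanger the benzyl ether ortho to the new ketone.

Step 9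
Reactants: 12 1-[2,5-bis(benzyloxy)-4-methoxyphenyl]-2-methoxyethanone; 5 4-(benzyloxy)-2,6-dibromo-3,5-dimethoxybenzoyl chloride
Product: 15 7-(benzyloxy)-2-[2,5-bis(benzyloxy)-4-methoxyphenyl]-5-bromo-3,6,8-trimethoxy-4H-chromen-4-one, via lithium Z-enolate 13 (not isolated), via 2-methoxy-1,3-diketone 14 (not isolated)
Conditions: LiN(SiMe3)2 (2.1 equiv), THF, −78 °C; 5 (1.05 equiv), −78 → 0 °C; aq NH4Cl, phase cut, solvent swap to DMF; CuI (10 mol%), K2CO3 (2 equiv), DMF, 90 °C, Ar
Reagents that add atoms: none
Why: LiN(SiMe3)2 should give the lithium-chelated Z-enolate 13, whose carbon attacks the acyl chloride of 5 (Claisen-type C-acylation, forming C3–C4), and the second equivalent of base traps diketone 14 as its enolate and so drives the acylation forward. After the quench, K2CO3 regenerates the enolate in DMF, monovalent copper binds it, inserts into a C–Br bond ortho to the C4 carbonyl, and reductive elimination forms O1–C8a. The closest known reaction type is the CuI-catalysed intramolecular Ullmann O-arylation of 1-(2-haloaryl)-1,3-diketones to flavones and chromones. Ring C closes as a six-membered ring through the oxygen on the ring B side (6-exo-type attack at the aryl carbon, bromide leaving outside the ring); no stereocentre is made, the C3 centre of keto 14 being lost on enolisation. The step needs C- over O-acylation, which the chelated lithium enolate in THF and the excess base should secure, and a single closure, which is secured because the two bromides are equivalent by the mirror symmetry of ring A, the ring A-side oxygen could only form a four-membered ring, and after closure no nucleophile can reach the C5 bromide.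

Step 10
Reactants: 15 7-(benzyloxy)-2-[2,5-bis(benzyloxy)-4-methoxyphenyl]-5-bromo-3,6,8-trimethoxy-4H-chromen-4-one
Product: 16 7-(benzyloxy)-2-[2,5-bis(benzyloxy)-4-methoxyphenyl]-5-hydroxy-3,6,8-trimethoxy-4H-chromen-4-one
Conditions: Cu(acac)2 (5 mol%), N,N'-bis(4-hydroxy-2,6-dimethylphenyl)oxalamide (5 mol%), LiOH·H2O (2.5 equiv), DMSO/H2O (4:1), 80 °C, Ar; then aq HCl
Reagents that add atoms: lithium hydroxide monohydrate, [Li+].[OH-].O
Why: Copper-catalysed Ullmann-type hydroxylation of an aryl bromide should be favoured at C5 because the neighbouring C4 carbonyl chelates copper during insertion, the benzyl and methyl ethers are inert to LiOH, and the acidic work-up recloses any pyranone opened reversibly by hydroxide.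

Step 11
Reactants: 16 7-(benzyloxy)-2-[2,5-bis(benzyloxy)-4-methoxyphenyl]-5-hydroxy-3,6,8-trimethoxy-4H-chromen-4-one
Product: 17 5,7,2',5'-tetrahydroxy-3,6,8,4'-tetramethoxyflavone (5,7-dihydroxy-2-(2,5-dihydroxy-4-methoxyphenyl)-3,6,8-trimethoxy-4H-chromen-4-one)
Conditions: H2 (1 atm), 10% Pd/C, EtOAc/MeOH (1:1), rt; filtration under Ar
Reagents that add atoms: none
Why: Catalytic hydrogenolysis should cleave the three benzylic C–O bonds without touching the methyl ethers or the flavone C2=C3 bond at 1 atm; the bromine has already been replaced, so no hydrodehalogenation can interfere, and the hydroquinone product is kept under argon.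

**Compound list**

1 | syringic acid (4-hydroxy-3,5-dimethoxybenzoic acid) | COc1cc(C(=O)O)cc(OC)c1O | starting material
2 | benzyl 4-(benzyloxy)-3,5-dimethoxybenzoate | COc1cc(C(=O)OCc2ccccc2)cc(OC)c1OCc1ccccc1 | intermediate
3 | 4-(benzyloxy)-3,5-dimethoxybenzoic acid | COc1cc(C(=O)O)cc(OC)c1OCc1ccccc1 | intermediate
4 | 4-(benzyloxy)-2,6-dibromo-3,5-dimethoxybenzoic acid | COc1c(Br)c(C(=O)O)c(Br)c(OC)c1OCc1ccccc1 | intermediate
5 | 4-(benzyloxy)-2,6-dibromo-3,5-dimethoxybenzoyl chloride | COc1c(Br)c(C(=O)Cl)c(Br)c(OC)c1OCc1ccccc1 | intermediate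
6 | methoxyacetyl chloride | COCC(=O)Cl | starting material
7 | N,2-dimethoxy-N-methylacetamide | COCC(=O)N(C)OC | intermediate
8 | 2-methoxyhydroquinone (2-methoxybenzene-1,4-diol) | COc1cc(O)ccc1O | starting material
9 | 1,4-bis(benzyloxy)-2-methoxybenzene | COc1cc(OCc2ccccc2)ccc1OCc1ccccc1 | intermediate
10 | 1,4-bis(benzyloxy)-2-bromo-5-methoxybenzene | COc1cc(OCc2ccccc2)c(Br)cc1OCc1ccccc1 | intermediate
11 | [2,5-bis(benzyloxy)-4-methoxyphenyl]lithium (not isolated) | [Li]c1cc(OCc2ccccc2)c(OC)cc1OCc1ccccc1 | intermediate
12 | 1-[2,5-bis(benzyloxy)-4-methoxyphenyl]-2-methoxyethanone | COCC(=O)c1cc(OCc2ccccc2)c(OC)cc1OCc1ccccc1 | intermediate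
13 | lithium (Z)-1-[2,5-bis(benzyloxy)-4-methoxyphenyl]-2-methoxyethen-1-olate (not isolated) | [Li+].[O-]/C(=C\OC)c1cc(OCc2ccccc2)c(OC)cc1OCc1ccccc1 | intermediate
14 | 1-[4-(benzyloxy)-2,6-dibromo-3,5-dimethoxyphenyl]-3-[2,5-bis(benzyloxy)-4-methoxyphenyl]-2-methoxypropane-1,3-dione (not isolated; C2 racemic and enolisable) | COC(C(=O)c1c(Br)c(OC)c(OCc2ccccc2)c(OC)c1Br)C(=O)c1cc(OCc2ccccc2)c(OC)cc1OCc1ccccc1 | intermediate
15 | 7-(benzyloxy)-2-[2,5-bis(benzyloxy)-4-methoxyphenyl]-5-bromo-3,6,8-trimethoxy-4H-chromen-4-one | COc1c(-c2cc(OCc3ccccc3)c(OC)cc2OCc2ccccc2)oc2c(OC)c(OCc3ccccc3)c(OC)c(Br)c2c1=O | intermediate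
16 | 7-(benzyloxy)-2-[2,5-bis(benzyloxy)-4-methoxyphenyl]-5-hydroxy-3,6,8-trimethoxy-4H-chromen-4-one | COc1c(-c2cc(OCc3ccccc3)c(OC)cc2OCc2ccccc2)oc2c(OC)c(OCc3ccccc3)c(OC)c(O)c2c1=O | intermediate
17 | 5,7,2',5'-tetrahydroxy-3,6,8,4'-tetramethoxyflavone | COc1cc(O)c(-c2oc3c(OC)c(O)c(OC)c(O)c3c(=O)c2OC)cc1O | target

**Step count**

Total step count: 11.
Longest linear sequence: 7 steps (steps 1, 2, 3, 4, 9, 10, 11, from syringic acid).

**Steps most likely to fail**

Step 9. The acyl chloride carbon is shielded by two ortho bromines, so attack by the enolate carbon may be slow. O-acylation to an enol ester, or acylation of the silylamide base, could then take over. In the copper stage, loss of the second bromide by reduction is a further risk. The fallback replaces the acylation by an aldol addition and an oxidation. It sets out from 5, which is reduced with LiAlH(Ot-Bu)3 in THF at −78 °C to 4-(benzyloxy)-2,6-dibromo-3,5-dimethoxybenzaldehyde F1. Enolate 13, made from 12 with LiN(SiMe3)2, is added to this aldehyde at −78 °C; an aldehyde has no O-acylation channel and is far less shielded. This should give 3-[4-(benzyloxy)-2,6-dibromo-3,5-dimethoxyphenyl]-1-[2,5-bis(benzyloxy)-4-methoxyphenyl]-3-hydroxy-2-methoxypropan-1-one F2 as a mixture of diastereomers. Oxidation with Dess–Martin periodinane (CH2Cl2, NaHCO3) should then give diketone 14, where the route is rejoined; 14 is closed with CuI and K2CO3 in DMF as in the second stage of step 9.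

Step 10. Hydroxide may add at C2 and open the pyranone, after which retro-Claisen cleavage of the diketone would destroy the skeleton. Protodebromination may also outrun C–O bond formation at the doubly flanked C5. The fallback avoids free hydroxide by bringing in the oxygen as a fourth benzyl ether. It sets out from 15, which is coupled with benzyl alcohol (CuI, 3,4,7,8-tetramethyl-1,10-phenanthroline, Cs2CO3, BnOH, toluene, 110 °C) to give 5,7-bis(benzyloxy)-2-[2,5-bis(benzyloxy)-4-methoxyphenyl]-3,6,8-trimethoxy-4H-chromen-4-one F3. Hydrogenolysis of all four benzyl ethers under the conditions of step 11 should then give 17 directly, where the route is rejoined.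

Step 3. The second bromination may stall on the deactivated monobromo acid, and forcing it invites ipso attack at C1 with loss of CO2 or acidolysis of the benzyl ether by HBr. The fallback brominates at the ester stage, where there is no free carboxyl group and no HBr is formed. It sets out from 2, which is treated with NBS (2.3 equiv) and catalytic CF3CO2H in MeCN at 40 °C to give benzyl 4-(benzyloxy)-2,6-dibromo-3,5-dimethoxybenzoate F4. The hindered ester is then cleaved with KOt-Bu/H2O (2:1, "anhydrous hydroxide") in THF at rt and acidified, which should give 4, where the route is rejoined.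

Further compounds
F1 | step 9 | 4-(benzyloxy)-2,6-dibromo-3,5-dimethoxybenzaldehyde | COc1c(Br)c(C=O)c(Br)c(OC)c1OCc1ccccc1
F2 | step 9 | 3-[4-(benzyloxy)-2,6-dibromo-3,5-dimethoxyphenyl]-1-[2,5-bis(benzyloxy)-4-methoxyphenyl]-3-hydroxy-2-methoxypropan-1-one (diastereomer mixture, racemic) | COC(C(O)c1c(Br)c(OC)c(OCc2ccccc2)c(OC)c1Br)C(=O)c1cc(OCc2ccccc2)c(OC)cc1OCc1ccccc1
F3 | step 10 | 5,7-bis(benzyloxy)-2-[2,5-bis(benzyloxy)-4-methoxyphenyl]-3,6,8-trimethoxy-4H-chromen-4-one | COc1c(-c2cc(OCc3ccccc3)c(OC)cc2OCc2ccccc2)oc2c(OC)c(OCc3ccccc3)c(OC)c(OCc3ccccc3)c2c1=O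
F4 | step 3 | benzyl 4-(benzyloxy)-2,6-dibromo-3,5-dimethoxybenzoate | COc1c(Br)c(C(=O)OCc2ccccc2)c(Br)c(OC)c1OCc1ccccc1
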